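Remark on stereochemistry: the target is planar and has no stereocentre, stereogenic axis or configured double bond. It is therefore a single achiral compound, and no compound of the route needs a stereodescriptor.
Remark on notation: carbonyl ligands are written Cr=C=O in the SMILES strings. SMILES cannot express the η6 bond of 18, so its Cr(CO)3 unit is written as a separate fragment.

## Structural features

The target is a flavonol. A benzenoid A ring (C4a, C5–C8, C8a) is fused along C4a–C8a to a 4-pyranone C ring (O1, C2, C3, C4), and the B-ring phenyl is attached by the single bond C2–C1′. Seven carbons carry exocyclic oxygen besides the carbonyl: OH at C3, C5, C7, C3′ and C5′, and OMe at C8 and C4′. No stereocentres are present, so none stand next to each other and no enantiomer has to be selected.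

The fragile parts are the five free hydroxyls. The 3-hydroxy-4-pyranone enol and the electron-rich A ring oxidise easily in base and air, the pyranone opens with hard nucleophiles, and the C4=O/C3–OH and C4=O/C5–OH sites bind metals. The real difficulty is regiochemical. Exactly two of the seven oxygens are methyl ethers, and phloroglucinol-type arene chemistry separates the 5,7-dihydroxy-8-methoxy pattern poorly from its 6-methoxy isomer. On the B ring, C1′ lies para to the methoxy group and meta to both hydroxyls, a position that electrophilic substitution does not reach.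

The key step uses the para relation of C8–OMe and C5–OH on the A ring, which is the substitution pattern left by a methoxycarbene/alkyne/CO benzannulation. It also uses the fact that O1, C2, C3–O, C4, C4a, C8a and C8 map atom for atom onto a 5-hydroxy-2-(hydroxymethyl)-4-pyranone.

## Logic of the disconnections

**21 ⇒ 20.** The O–CH2Ph bonds at O3, O3′ and O5′ are cut. These three hydroxyls must stay masked through the acyl chloride, chromate and carbene stages, and a single ether type lets them be removed together under neutral conditions. The gain is that the chelating, air-sensitive pentaol exists only in the last flask. The forward step must cleave three benzyl ethers without touching C2=C3, C4=O or the two methyl ethers.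

**20 ⇒ 19.** The C7–O bond is exchanged for C7–B. An oxygen-bearing alkyne offers no dependable orientation, whereas boron steers the annulation and is later replaced by oxygen at the same carbon. The whole 5,7,8-oxygen pattern is thereby reduced to the question of where boron sits. The oxidant must be mild enough for a 4-methoxyphenol and for a base-sensitive pyranone.

**19 ⇒ 16 + 17.** C8–C7, C6–C5 and C5–C4a are cut, and C5 with its oxygen goes back to a carbonyl ligand on the metal.
- The cut is made here because the mechanism then places every A-ring substituent. The carbene methoxy group becomes 8-OMe, the ligand becomes 5-OH, and the alkyne delivers C6–H and C7–B.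
- A tetrasubstituted benzene ring is removed in one operation, leaving a monocyclic pyranone.
- The forward step requires the boron-bearing alkyne carbon to bond to C8, CO insertion to precede ring closure, and the metal to be removed from 18 without oxidising the new hydroquinone monoether.

**16 ⇒ 12 + 13.** The Cr=C8 bond and the carbene O–CH3 bond are cut, by way of 15 and 14. C8 is already attached to the pyranone as an acyl carbon, so pairing it with a metal-centred nucleophile avoids metalating the ring. The organometallic problem becomes an acylation followed by an O-alkylation. The strongly reducing 14 must attack only the acyl chloride, and the methylating agent must be limited to one equivalent, because 4-pyranone carbonyls themselves alkylate to pyrylium salts.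

**12 ⇒ 11 ⇒ 9.** The C8–Cl bond and then two C8–O bonds are removed, passing through 10, which brings C8 back to the alcohol level. This is pure oxidation-state adjustment of a carbon that is present from the start. The oxidant must spare a trialkoxyarene and three benzyl ethers. The chlorinating agent must be metered so that C4=O is not converted into a chloropyrylium ion.

**9 ⇒ 8 + 5.** The C2–C1′ bond is cut. It is the only bond between the two halves and joins two sp2 carbons, so the route becomes convergent with two fragments of similar size. The forward coupling needs a halide at the pyranone carbon next to O1 and a boron atom at C1′. It must also tolerate a free primary alcohol and a ring that does not survive hydroxide.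

**8 ⇒ 7 ⇒ 6.** The O3–benzyl bond and the C2–Br bond are cut. Halogenation comes first because the free enol is what makes this carbon nucleophilic; after etherification that activation is lost. Two simple steps lead back to a bulk chemical. The etherification must distinguish the acidic enol from the primary alcohol.

**5 ⇒ 4 ⇒ 1.** The two O–benzyl bonds and then the C1′–B bond are cut, the latter through 3 and 2.
- The order matters. Electrophilic halogenation of 1 or its ethers goes ortho or para to the flanking oxygens and misses C1′.
- A sterically governed C–H borylation carried out after benzylation would have to compete with six unhindered C–H bonds on the two benzyl rings.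
- Borylating the transiently O-masked diol first leaves one accessible C–H bond. The forward step therefore depends on complete O-masking and on steric rather than directed selectivity.

## Other disconnections considered

**Alternative 1:** The cut removes C4 and separates both sides of the C ring. C4a–C4, C4–C3 and O1–C2 are broken, which leads to 3,5-bis(benzyloxy)-2-iodo-6-methoxyphenol (A2), 1,3-bis(benzyloxy)-5-ethynyl-2-methoxybenzene (A3) and carbon monoxide (A4). In the forward direction palladium(0) would insert into the C–I bond of A2, take up A4 and transfer the acyl group to A3. A secondary amine would then add to the ynone and pass its β-carbon to the phenol oxygen, closing the pyranone of 5,7-bis(benzyloxy)-2-[3,5-bis(benzyloxy)-4-methoxyphenyl]-8-methoxy-4H-chromen-4-one (A1).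
- In its favour: it forms three bonds and one ring in one flask, which equals the chosen plan. It is catalytic in an easily handled metal, which is better than a full equivalent of toxic chromium. Its reaction class is well tried on 2-iodophenols, which is also better than an untried pyranonyl carbene.
- Against it here: A1 carries hydrogen at C3, so the flavonol oxygen needs a further oxidation on a substrate with four benzyl ethers.
- The C–I bond of A2 sits between OH and OBn on an electron-rich ring. This slows oxidative addition and CO uptake and invites direct alkynylation with benzofuran formation. Closure can also go 5-exo to an aurone.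
- Above all, the five contiguous substituents of A2, with only one of the two oxygens beside the methoxy group left free, must be set by arene substitution rules and selective protection. That is the problem the chosen plan settles by mechanism.
- Step economy: the two are close, possibly one step shorter for this alternative. Its steps are individually safer but its selectivity problems are spread over more of them.

**Alternative 2:** The cut is O1–C8a alone. It leads to 2-(benzyloxy)-1-[4-(benzyloxy)-2,5-dimethoxyphenyl]-3-[3,5-bis(benzyloxy)-4-methoxyphenyl]propane-1,3-dione (A6). Forward, anodic or cerium(IV) oxidative demethylation would give the acylquinone 2-{2-(benzyloxy)-3-[3,5-bis(benzyloxy)-4-methoxyphenyl]-3-oxopropanoyl}-5-(benzyloxy)-1,4-benzoquinone (A7). Its enol oxygen would add to the doubly activated C8a, and tautomerisation would give 3,7-bis(benzyloxy)-2-[3,5-bis(benzyloxy)-4-methoxyphenyl]-5,8-dihydroxy-4H-chromen-4-one (A5).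
- In its favour: the C3 oxygen is present from the outset, as in the chosen plan. The A ring comes from a simple 1,2,4-trioxygenated arene whose acylation site is unambiguous, so O1–C8a forms at a C–H position without a pre-set phenol. No stoichiometric heavy metal is needed in the anodic version, which is a clear advantage. The 5-OH/8-OH pair of A5 is differentiated by chelation, so selective 8-O-methylation is credible.
- Against it here: A6 contains a second trialkoxyarene, four benzyl ethers and an enolisable 2-alkoxy-1,3-diketone, all within reach of the same oxidant.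
- The 7-benzyloxy group of A7 is a vinylogous ester open to addition–elimination.
- A5 is a hydroquinone that is easier to oxidise than A6, so over-oxidation must be corrected reductively.
- One extra methylation step is needed to restore the methyl ether that was just removed.
- Comparison: only one bond forms, against three in the chosen plan. The mechanism fixes the 5,8-para relation as firmly as the benzannulation does, so the two are equal on that point. The sequence is probably one or two steps shorter, but everything rests on chemoselective oxidation.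

**Alternative 3:** The cuts are O1–C2 and C3–I. They lead to 1-[4,6-bis(benzyloxy)-2-hydroxy-3-methoxyphenyl]-3-[3,5-bis(benzyloxy)-4-methoxyphenyl]prop-2-yn-1-one (A9). Forward, an iodonium source would activate the triple bond, and the C8a phenol would attack the aryl-bearing alkyne carbon in a 6-endo-dig closure. The product would be 5,7-bis(benzyloxy)-2-[3,5-bis(benzyloxy)-4-methoxyphenyl]-3-iodo-8-methoxy-4H-chromen-4-one (A8).
- In its favour: ynone polarisation and the B-ring donor both direct the attack to C2, so the ring size is better secured than in Alternative 1. The conditions are mild and need no transition metal, which is better than the chosen plan. The iodine lands exactly at the carbon that needs oxygen.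
- Against it here: C6–H of the A ring lies between two benzyloxy groups and, like the B ring, competes for the electrophile.
- A free-phenol ynone can cyclise prematurely, and under base in the 5-exo sense.
- Turning the hindered C3–I of A8 into C3–O costs one or two further steps of copper-mediated coupling or metalation–boration–oxidation.
- A9 needs the same fully differentiated pentasubstituted A ring as A2, which must be built by substitution rules.
- Comparison: two bonds and one ring are formed, against three bonds and one ring. The key step itself rests on firmer ground than the benzannulation. The chosen plan keeps the advantage of starting with C3–O in place and of assigning the A-ring pattern by mechanism. Overall length should be similar.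

Key step: step 9

## Route

Step 1
Reactants: 1 2-methoxyresorcinol (2-methoxybenzene-1,3-diol)
Product: 4 2-methoxy-5-(4,4,5,5-tetramethyl-1,3,2-dioxaborolan-2-yl)benzene-1,3-diol, via bis(O-boryl) ether 2 (not isolated), via C5-borylated bis(O-boryl) ether 3 (not isolated)
Conditions: HBpin (2.2 equiv), THF, rt; then [Ir(OMe)(cod)]2 (1.5 mol %), dtbpy (3 mol %), B2pin2 (1.0 equiv), 80 °C; MeOH, rt
Reagents that add atoms: bis(pinacolato)diboron CC1(C)OB(OC1(C)C)B1OC(C)(C)C(C)(C)O1; pinacolborane [H]B1OC(C)(C)C(C)(C)O1 (its atoms stay only in 2 and 3)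
Why: Iridium-catalysed aromatic C–H borylation (Hartwig–Miyaura type) is sterically governed, and once both phenols are masked in the flask as O-boryl ethers, C5 is the only ring C–H without an ortho neighbour. Methanol then cleaves only the O–B bonds, and borylating before benzylation removes any competition from benzyl-ring C–H bonds.

Step 2
Reactants: 4 2-methoxy-5-(4,4,5,5-tetramethyl-1,3,2-dioxaborolan-2-yl)benzene-1,3-diol
Product: 5 2-[3,5-bis(benzyloxy)-4-methoxyphenyl]-4,4,5,5-tetramethyl-1,3,2-dioxaborolane
Conditions: BnBr (2.3 equiv), K2CO3 (3 equiv), acetone, reflux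
Reagents that add atoms: benzyl bromide BrCc1ccccc1
Why: Williamson etherification of two equivalent phenols; aryl pinacol boronates tolerate anhydrous carbonate and alkyl halides.

Step 3
Reactants: 6 kojic acid (5-hydroxy-2-(hydroxymethyl)-4H-pyran-4-one)
Product: 7 2-bromo-3-hydroxy-6-(hydroxymethyl)-4H-pyran-4-one (6-bromokojic acid)
Conditions: NBS (1.05 equiv), MeCN, 0 °C to rt
Reagents that add atoms: N-bromosuccinimide O=C1CCC(=O)N1Br
Why: Electrophilic halogenation of an enol; the carbon next to the free enolic OH and to the ring oxygen is the nucleophilic site of kojic acid, so substitution should occur only there.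

Step 4
Reactants: 7 2-bromo-3-hydroxy-6-(hydroxymethyl)-4H-pyran-4-one
Product: 8 3-(benzyloxy)-2-bromo-6-(hydroxymethyl)-4H-pyran-4-one
Conditions: BnBr (1.1 equiv), K2CO3 (1.5 equiv), DMF, 50 °C
Reagents that add atoms: benzyl bromide BrCc1ccccc1
Why: Williamson etherification; carbonate deprotonates only the acidic enol (pKa about 8), so the primary alcohol stays free.

Step 5
Reactants: 8 3-(benzyloxy)-2-bromo-6-(hydroxymethyl)-4H-pyran-4-one; 5 2-[3,5-bis(benzyloxy)-4-methoxyphenyl]-4,4,5,5-tetramethyl-1,3,2-dioxaborolane
Product: 9 5-(benzyloxy)-6-[3,5-bis(benzyloxy)-4-methoxyphenyl]-2-(hydroxymethyl)-4H-pyran-4-one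
Conditions: Pd(dppf)Cl2 (5 mol %), K2CO3 (2.5 equiv), 1,4-dioxane/H2O 5:1, 85 °C
Reagents that add atoms: none
Why: Suzuki–Miyaura coupling; the C–Br bond is a vinylogous acyl bromide and adds readily to palladium(0), and the boronate has no ortho substituent. Carbonate is mild enough for the pyranone ring and the free alcohol.

Step 6
Reactants: 9 5-(benzyloxy)-6-[3,5-bis(benzyloxy)-4-methoxyphenyl]-2-(hydroxymethyl)-4H-pyran-4-one
Product: 11 5-(benzyloxy)-6-[3,5-bis(benzyloxy)-4-methoxyphenyl]-4-oxo-4H-pyran-2-carboxylic acid, via pyranone-2-carbaldehyde 10 (not isolated)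
Conditions: TEMPO (0.2 equiv), PhI(OAc)2 (2.2 equiv), MeCN/H2O 1:1, rt
Reagents that add atoms: water O
Why: Oxoammonium (TEMPO/hypervalent iodine) oxidation of a primary alcohol through the aldehyde hydrate to the acid. The reagent is halogen-free and non-acidic, so the trialkoxyarene and the benzyl ethers should be left alone.

Step 7
Reactants: 11 5-(benzyloxy)-6-[3,5-bis(benzyloxy)-4-methoxyphenyl]-4-oxo-4H-pyran-2-carboxylic acid
Product: 12 5-(benzyloxy)-6-[3,5-bis(benzyloxy)-4-methoxyphenyl]-4-oxo-4H-pyran-2-carbonyl chloride
Conditions: (COCl)2 (1.2 equiv), DMF (cat.), CH2Cl2, 0 °C to rt; evaporate, use crude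
Reagents that add atoms: oxalyl chloride O=C(Cl)C(=O)Cl
Why: Vilsmeier-catalysed acid chloride formation, routine for 5-alkoxy-4-oxopyran-2-carboxylic acids. A small excess of reagent and a low temperature should keep C4=O from being converted into a chloropyrylium ion.

Step 8
Reactants: 12 5-(benzyloxy)-6-[3,5-bis(benzyloxy)-4-methoxyphenyl]-4-oxo-4H-pyran-2-carbonyl chloride; 13 chromium hexacarbonyl
Product: 16 pentacarbonyl{[5-(benzyloxy)-6-[3,5-bis(benzyloxy)-4-methoxyphenyl]-4-oxo-4H-pyran-2-yl](methoxy)carbene}chromium, via disodium pentacarbonylchromate 14 (not isolated), via sodium acylchromate 15 (not isolated)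
Conditions: 13 (1.1 equiv), sodium naphthalenide (2.1 equiv), THF, −78 to 0 °C; 12, THF, −78 to 0 °C; evaporate; Me3OBF4 (1.05 equiv), CH2Cl2, 0 °C; chromatography under Ar
Reagents that add atoms: trimethyloxonium tetrafluoroborate C[O+](C)C.F[B-](F)(F)F
Why: Semmelhack–Hegedus entry to Fischer carbenes, in which the metal dianion displaces chloride at the acyl carbon and the anionic oxygen of 15 is then O-alkylated with Meerwein salt. A slight excess of 13 consumes all the naphthalenide, so benzyl ethers and pyranone meet only 14. The acylate oxygen is far more nucleophilic than the neutral pyranone carbonyl, so about one equivalent of the salt should alkylate it selectively.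

Step 9
Reactants: 16 pentacarbonyl{[5-(benzyloxy)-6-[3,5-bis(benzyloxy)-4-methoxyphenyl]-4-oxo-4H-pyran-2-yl](methoxy)carbene}chromium; 17 2-ethynyl-4,4,5,5-tetramethyl-1,3,2-dioxaborolane
Product: 19 3-(benzyloxy)-2-[3,5-bis(benzyloxy)-4-methoxyphenyl]-5-hydroxy-8-methoxy-7-(4,4,5,5-tetramethyl-1,3,2-dioxaborolan-2-yl)-4H-chromen-4-one, via tricarbonylchromium π-complex 18 (not isolated)
Conditions: 17 (2 equiv), THF (0.05 M), 50 °C, Ar, 16 h; then air, MeCN, rt; aq. EDTA wash
Reagents that add atoms: none
Why: This is a Dötz benzannulation of a cyclic α-alkoxyalkenyl Fischer carbene; the closest known cases are dihydropyranyl and furyl methoxycarbene complexes, which give chromans and benzofurans, and the benzannulation of alkenyl and aryl complexes with 1-alkynyl pinacol boronates. Thermal loss of one cis carbonyl from 16 frees a site for 17, which inserts into the Cr=C8 bond to give an η1,η3-vinylcarbene and so forms C8–C7. Migration of a carbonyl ligand to the new carbene carbon C6 forms C6–C5 and gives the chromium-bound dienylketene O=C5=C6–C7=C8–C8a=C4a. The single new ring, the six-membered carbocyclic A ring, closes by 6π electrocyclisation of this ketene with formation of C5–C4a, and the resulting cyclohexadienone, whose C4a–H is also α to C4=O, enolises at once to the C5 phenol, which is held by a hydrogen bond to C4=O. No stereocentre is created, so no stereocontrol element is needed. The step needs the boron-bearing alkyne carbon to bond to C8 against the usual steric rule; this rests on the contrasteric bias of boryl- and stannylalkynes, ascribed to an attractive contact between the electron-poor heteroatom and a carbonyl ligand in the vinylcarbene, which here has to outweigh only the bulk of a planar boronate. It also needs CO insertion to outrun closure to a five-membered ring, which is favoured by chromium, by the methoxy donor, by an alkenyl rather than aryl carbene substituent and by a donor solvent at moderate temperature, and C4a is the only carbon at which the ketene can close. Chromium is removed from 18 with air and not with cerium(IV), which would turn the 4-methoxyphenol into a quinone and destroy the 8-OMe.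

Step 10
Reactants: 19 3-(benzyloxy)-2-[3,5-bis(benzyloxy)-4-methoxyphenyl]-5-hydroxy-8-methoxy-7-(4,4,5,5-tetramethyl-1,3,2-dioxaborolan-2-yl)-4H-chromen-4-one
Product: 20 3-(benzyloxy)-2-[3,5-bis(benzyloxy)-4-methoxyphenyl]-5,7-dihydroxy-8-methoxy-4H-chromen-4-one
Conditions: NaBO3·4H2O (3 equiv), THF/H2O 1:1, rt; aq. NH4Cl
Reagents that add atoms: sodium perborate (used as the tetrahydrate) [Na+].[Na+].O[B-]1(O)OO[B-](O)(O)OO1
Why: Oxidation of an arylboronate by peroxide addition to boron and 1,2-aryl migration, which places oxygen on the carbon that carried boron. Perborate is less basic and less nucleophilic than alkaline hydrogen peroxide, which should protect C2 of the pyranone and the hydroquinone monoether.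

Step 11
Reactants: 20 3-(benzyloxy)-2-[3,5-bis(benzyloxy)-4-methoxyphenyl]-5,7-dihydroxy-8-methoxy-4H-chromen-4-one
Product: 21 2-(3,5-dihydroxy-4-methoxyphenyl)-3,5,7-trihydroxy-8-methoxy-4H-chromen-4-one (target)
Conditions: H2 (1 atm), 10 % Pd/C, EtOAc/MeOH 1:1, rt; filter under Ar
Reagents that add atoms: none
Why: Catalytic hydrogenolysis of three benzyl ethers, the standard last step for benzylated flavonols. The fully substituted, conjugated C2=C3 bond and the methyl ethers are not expected to react at one atmosphere.

## Compound list

1 | 2-methoxyresorcinol (2-methoxybenzene-1,3-diol) | COc1c(O)cccc1O | starting material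
2 | 2,2′-[(2-methoxy-1,3-phenylene)bis(oxy)]bis(4,4,5,5-tetramethyl-1,3,2-dioxaborolane) | COc1c(OB2OC(C)(C)C(C)(C)O2)cccc1OB1OC(C)(C)C(C)(C)O1 | intermediate
3 | 2,2′-{[2-methoxy-5-(4,4,5,5-tetramethyl-1,3,2-dioxaborolan-2-yl)-1,3-phenylene]bis(oxy)}bis(4,4,5,5-tetramethyl-1,3,2-dioxaborolane) | COc1c(OB2OC(C)(C)C(C)(C)O2)cc(B2OC(C)(C)C(C)(C)O2)cc1OB1OC(C)(C)C(C)(C)O1 | intermediate
4 | 2-methoxy-5-(4,4,5,5-tetramethyl-1,3,2-dioxaborolan-2-yl)benzene-1,3-diol | COc1c(O)cc(B2OC(C)(C)C(C)(C)O2)cc1O | intermediate
5 | 2-[3,5-bis(benzyloxy)-4-methoxyphenyl]-4,4,5,5-tetramethyl-1,3,2-dioxaborolane | COc1c(OCc2ccccc2)cc(B2OC(C)(C)C(C)(C)O2)cc1OCc1ccccc1 | intermediate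
6 | kojic acid (5-hydroxy-2-(hydroxymethyl)-4H-pyran-4-one) | O=c1cc(CO)occ1O | starting material
7 | 2-bromo-3-hydroxy-6-(hydroxymethyl)-4H-pyran-4-one | O=c1cc(CO)oc(Br)c1O | intermediate
8 | 3-(benzyloxy)-2-bromo-6-(hydroxymethyl)-4H-pyran-4-one | O=c1cc(CO)oc(Br)c1OCc1ccccc1 | intermediate
9 | 5-(benzyloxy)-6-[3,5-bis(benzyloxy)-4-methoxyphenyl]-2-(hydroxymethyl)-4H-pyran-4-one | COc1c(OCc2ccccc2)cc(-c2oc(CO)cc(=O)c2OCc2ccccc2)cc1OCc1ccccc1 | intermediate
10 | 5-(benzyloxy)-6-[3,5-bis(benzyloxy)-4-methoxyphenyl]-4-oxo-4H-pyran-2-carbaldehyde | COc1c(OCc2ccccc2)cc(-c2oc(C=O)cc(=O)c2OCc2ccccc2)cc1OCc1ccccc1 | intermediate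
11 | 5-(benzyloxy)-6-[3,5-bis(benzyloxy)-4-methoxyphenyl]-4-oxo-4H-pyran-2-carboxylic acid | COc1c(OCc2ccccc2)cc(-c2oc(C(=O)O)cc(=O)c2OCc2ccccc2)cc1OCc1ccccc1 | intermediate
12 | 5-(benzyloxy)-6-[3,5-bis(benzyloxy)-4-methoxyphenyl]-4-oxo-4H-pyran-2-carbonyl chloride | COc1c(OCc2ccccc2)cc(-c2oc(C(=O)Cl)cc(=O)c2OCc2ccccc2)cc1OCc1ccccc1 | intermediate
13 | chromium hexacarbonyl | O=C=[Cr](=C=O)(=C=O)(=C=O)(=C=O)=C=O | starting material
14 | disodium pentacarbonylchromate | [Na+].[Na+].O=C=[Cr-2](=C=O)(=C=O)(=C=O)=C=O | intermediate
15 | sodium pentacarbonyl{[5-(benzyloxy)-6-[3,5-bis(benzyloxy)-4-methoxyphenyl]-4-oxo-4H-pyran-2-yl]carbonyl}chromate, drawn as the oxidocarbene | [Na+].[O-]C(=[Cr](=C=O)(=C=O)(=C=O)(=C=O)=C=O)c1cc(=O)c(OCc2ccccc2)c(-c2cc(OCc3ccccc3)c(OC)c(OCc3ccccc3)c2)o1 | intermediate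
16 | pentacarbonyl{[5-(benzyloxy)-6-[3,5-bis(benzyloxy)-4-methoxyphenyl]-4-oxo-4H-pyran-2-yl](methoxy)carbene}chromium | COC(=[Cr](=C=O)(=C=O)(=C=O)(=C=O)=C=O)c1cc(=O)c(OCc2ccccc2)c(-c2cc(OCc3ccccc3)c(OC)c(OCc3ccccc3)c2)o1 | intermediate
17 | 2-ethynyl-4,4,5,5-tetramethyl-1,3,2-dioxaborolane | C#CB1OC(C)(C)C(C)(C)O1 | starting material
18 | tricarbonyl(η6-A-ring) chromium complex of 19, with the metal fragment written as a separate component | COc1c(OCc2ccccc2)cc(-c2oc3c(OC)c(B4OC(C)(C)C(C)(C)O4)cc(O)c3c(=O)c2OCc2ccccc2)cc1OCc1ccccc1.O=C=[Cr](=C=O)=C=O | intermediate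
19 | 3-(benzyloxy)-2-[3,5-bis(benzyloxy)-4-methoxyphenyl]-5-hydroxy-8-methoxy-7-(4,4,5,5-tetramethyl-1,3,2-dioxaborolan-2-yl)-4H-chromen-4-one | COc1c(OCc2ccccc2)cc(-c2oc3c(OC)c(B4OC(C)(C)C(C)(C)O4)cc(O)c3c(=O)c2OCc2ccccc2)cc1OCc1ccccc1 | intermediate
20 | 3-(benzyloxy)-2-[3,5-bis(benzyloxy)-4-methoxyphenyl]-5,7-dihydroxy-8-methoxy-4H-chromen-4-one | COc1c(OCc2ccccc2)cc(-c2oc3c(OC)c(O)cc(O)c3c(=O)c2OCc2ccccc2)cc1OCc1ccccc1 | intermediate
21 | 2-(3,5-dihydroxy-4-methoxyphenyl)-3,5,7-trihydroxy-8-methoxy-4H-chromen-4-one | COc1c(O)cc(-c2oc3c(OC)c(O)cc(O)c3c(=O)c2O)cc1O | target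

## Step count and risks

Total step count: 11.
Longest linear sequence: 9 steps. This applies to steps 3–11 from 6 and equally to steps 1, 2 and 5–11 from 1.

**Step 9 (key step).**
- The most likely failure is alkyne insertion in the sterically normal sense. Boron would then sit next to the ketene carbon, and C6 rather than C7 would end up oxygenated.
- The opposing bias is best established for internal alkynylboronates and for stannylalkynes. A terminal alkyne gives sterics its greatest influence.
- Further hazards are ring closure without CO uptake to a five-membered ring, thermal decay of an unusually electron-poor carbene complex before CO loss, and protodeboronation of the alkyne or the product.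
- Fallback, from 16 to 20: the terminal alkyne is replaced by 4,4,5,5-tetramethyl-2-[(trimethylsilyl)ethynyl]-1,3,2-dioxaborolane F1. The bulky silyl group prefers the position next to the ketene carbon, so steric and electronic preferences agree.
- Benzannulation, at a somewhat higher temperature if the silylketene is slow to close, should give 3-(benzyloxy)-2-[3,5-bis(benzyloxy)-4-methoxyphenyl]-5-hydroxy-8-methoxy-7-(4,4,5,5-tetramethyl-1,3,2-dioxaborolan-2-yl)-6-(trimethylsilyl)-4H-chromen-4-one F2.
- Perborate oxidation should give 3-(benzyloxy)-2-[3,5-bis(benzyloxy)-4-methoxyphenyl]-5,7-dihydroxy-8-methoxy-6-(trimethylsilyl)-4H-chromen-4-one F3.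
- Protodesilylation with trifluoroacetic acid in CH2Cl2 should then be easy at a carbon flanked by two hydroxyls, and it rejoins the route at 20.

**Step 8.**
- The most likely failure is electron transfer from the strongly reducing dianion to the electron-poor pyranone acyl chloride, or its attack on the ring, in place of clean acyl substitution.
- A second hazard is alkylation of the pyranone carbonyl to a pyrylium ion during the methylation.
- Fallback, from 11 to 16: this is the classical organolithium entry to Fischer carbenes, which avoids the dianion. Silver-catalysed protodecarboxylation (Ag2CO3 cat., AcOH, DMSO, 120 °C) should give 3-(benzyloxy)-2-[3,5-bis(benzyloxy)-4-methoxyphenyl]-4H-pyran-4-one F4.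
- Deprotonation next to the ring oxygen with lithium tetramethylpiperidide in THF at −78 °C, as is done with chromones, should give [5-(benzyloxy)-6-[3,5-bis(benzyloxy)-4-methoxyphenyl]-4-oxo-4H-pyran-2-yl]lithium F5.
- Transfer onto a suspension of 13 should give the lithium acylchromate F6. Methylation with one equivalent of Me3OBF4 rejoins the route at 16.

**Step 1.**
- The most likely failures are incomplete O-masking, so that free phenol slows the catalyst, borylation ortho to an O-boryl group through an attractive substrate–ligand contact, and a second borylation.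
- Fallback, from 1 to 4: the transient masks are replaced by isolated, bulky acyl groups. Pivaloyl chloride and pyridine should give 2-methoxy-1,3-phenylene bis(2,2-dimethylpropanoate) F7.
- The same iridium catalysis should give 2-methoxy-5-(4,4,5,5-tetramethyl-1,3,2-dioxaborolan-2-yl)-1,3-phenylene bis(2,2-dimethylpropanoate) F8. The tert-butyl groups have no arene C–H bonds and shield C4 and C6.
- Methanolysis with K2CO3 in MeOH at rt rejoins the route at 4.

**Step 10.**
- The most likely failures are protodeboronation of the electron-rich boronate during isolation or in the aqueous base, peroxide addition at C2 with ring opening, and oxidation of the hydroquinone monoether. Carrying 19 forward without chromatography lowers the first risk.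
- Fallback, from 19 to 21: the peroxide is given up in favour of a copper(II)-mediated oxidative C–O coupling of Chan–Lam type with benzyl alcohol (Cu(OAc)2, pyridine, molecular sieves, air, CH2Cl2).
- This should give 3,7-bis(benzyloxy)-2-[3,5-bis(benzyloxy)-4-methoxyphenyl]-5-hydroxy-8-methoxy-4H-chromen-4-one F9. The chelated 5-OH should be a poor competitor in the coupling.
- Hydrogenolysis under the conditions of step 11 then removes four benzyl groups and reaches 21 directly, so the step count does not change.

## Further compounds

F1 | step 9 | 4,4,5,5-tetramethyl-2-[(trimethylsilyl)ethynyl]-1,3,2-dioxaborolane | C[Si](C)(C)C#CB1OC(C)(C)C(C)(C)O1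
F2 | step 9 | 3-(benzyloxy)-2-[3,5-bis(benzyloxy)-4-methoxyphenyl]-5-hydroxy-8-methoxy-7-(4,4,5,5-tetramethyl-1,3,2-dioxaborolan-2-yl)-6-(trimethylsilyl)-4H-chromen-4-one | COc1c(OCc2ccccc2)cc(-c2oc3c(OC)c(B4OC(C)(C)C(C)(C)O4)c([Si](C)(C)C)c(O)c3c(=O)c2OCc2ccccc2)cc1OCc1ccccc1
F3 | step 9 | 3-(benzyloxy)-2-[3,5-bis(benzyloxy)-4-methoxyphenyl]-5,7-dihydroxy-8-methoxy-6-(trimethylsilyl)-4H-chromen-4-one | COc1c(OCc2ccccc2)cc(-c2oc3c(OC)c(O)c([Si](C)(C)C)c(O)c3c(=O)c2OCc2ccccc2)cc1OCc1ccccc1
F4 | step 8 | 3-(benzyloxy)-2-[3,5-bis(benzyloxy)-4-methoxyphenyl]-4H-pyran-4-one | COc1c(OCc2ccccc2)cc(-c2occc(=O)c2OCc2ccccc2)cc1OCc1ccccc1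
F5 | step 8 | [5-(benzyloxy)-6-[3,5-bis(benzyloxy)-4-methoxyphenyl]-4-oxo-4H-pyran-2-yl]lithium | [Li]c1cc(=O)c(OCc2ccccc2)c(-c2cc(OCc3ccccc3)c(OC)c(OCc3ccccc3)c2)o1
F6 | step 8 | lithium pentacarbonyl{[5-(benzyloxy)-6-[3,5-bis(benzyloxy)-4-methoxyphenyl]-4-oxo-4H-pyran-2-yl]carbonyl}chromate | [Li+].[O-]C(=[Cr](=C=O)(=C=O)(=C=O)(=C=O)=C=O)c1cc(=O)c(OCc2ccccc2)c(-c2cc(OCc3ccccc3)c(OC)c(OCc3ccccc3)c2)o1
F7 | step 1 | 2-methoxy-1,3-phenylene bis(2,2-dimethylpropanoate) | COc1c(OC(=O)C(C)(C)C)cccc1OC(=O)C(C)(C)C
F8 | step 1 | 2-methoxy-5-(4,4,5,5-tetramethyl-1,3,2-dioxaborolan-2-yl)-1,3-phenylene bis(2,2-dimethylpropanoate) | COc1c(OC(=O)C(C)(C)C)cc(B2OC(C)(C)C(C)(C)O2)cc1OC(=O)C(C)(C)C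
F9 | step 10 | 3,7-bis(benzyloxy)-2-[3,5-bis(benzyloxy)-4-methoxyphenyl]-5-hydroxy-8-methoxy-4H-chromen-4-one | COc1c(OCc2ccccc2)cc(-c2oc3c(OC)c(OCc4ccccc4)cc(O)c3c(=O)c2OCc2ccccc2)cc1OCc1ccccc1
A1 | alternative 1 | 5,7-bis(benzyloxy)-2-[3,5-bis(benzyloxy)-4-methoxyphenyl]-8-methoxy-4H-chromen-4-one | COc1c(OCc2ccccc2)cc(-c2cc(=O)c3c(OCc4ccccc4)cc(OCc4ccccc4)c(OC)c3o2)cc1OCc1ccccc1
A2 | alternative 1 | 3,5-bis(benzyloxy)-2-iodo-6-methoxyphenol | COc1c(O)c(I)c(OCc2ccccc2)cc1OCc1ccccc1
A3 | alternative 1 | 1,3-bis(benzyloxy)-5-ethynyl-2-methoxybenzene | C#Cc1cc(OCc2ccccc2)c(OC)c(OCc2ccccc2)c1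
A4 | alternative 1 | carbon monoxide | [C-]#[O+]
A5 | alternative 2 | 3,7-bis(benzyloxy)-2-[3,5-bis(benzyloxy)-4-methoxyphenyl]-5,8-dihydroxy-4H-chromen-4-one | COc1c(OCc2ccccc2)cc(-c2oc3c(O)c(OCc4ccccc4)cc(O)c3c(=O)c2OCc2ccccc2)cc1OCc1ccccc1
A6 | alternative 2 | 2-(benzyloxy)-1-[4-(benzyloxy)-2,5-dimethoxyphenyl]-3-[3,5-bis(benzyloxy)-4-methoxyphenyl]propane-1,3-dione | COc1cc(OCc2ccccc2)c(OC)cc1C(=O)C(OCc1ccccc1)C(=O)c1cc(OCc2ccccc2)c(OC)c(OCc2ccccc2)c1
A7 | alternative 2 | 2-{2-(benzyloxy)-3-[3,5-bis(benzyloxy)-4-methoxyphenyl]-3-oxopropanoyl}-5-(benzyloxy)-1,4-benzoquinone | O=C1C=C(OCc2ccccc2)C(=O)C=C1C(=O)C(OCc1ccccc1)C(=O)c1cc(OCc2ccccc2)c(OC)c(OCc2ccccc2)c1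
A8 | alternative 3 | 5,7-bis(benzyloxy)-2-[3,5-bis(benzyloxy)-4-methoxyphenyl]-3-iodo-8-methoxy-4H-chromen-4-one | COc1c(OCc2ccccc2)cc(-c2oc3c(OC)c(OCc4ccccc4)cc(OCc4ccccc4)c3c(=O)c2I)cc1OCc1ccccc1
A9 | alternative 3 | 1-[4,6-bis(benzyloxy)-2-hydroxy-3-methoxyphenyl]-3-[3,5-bis(benzyloxy)-4-methoxyphenyl]prop-2-yn-1-one | COc1c(O)c(C(=O)C#Cc2cc(OCc3ccccc3)c(OC)c(OCc3ccccc3)c2)c(OCc2ccccc2)cc1OCc1ccccc1
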